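Readings and results are calculated for substances that don't exist.

**Amounts first.** You charge 0.10 M of solid electrophile and 1.10 equiv of free base, and hold the gas at 43 mM. You asked for a quick number, so here is mine.

| flask | solid electrophile | free base | gas | remark | time |
|---|---|---|---|---|---|
| south-east | 0.10 M | 0.55 equiv | 43 mM (held) | run made earlier |  |
| north-west | 0.10 M | 0.83 equiv | 43 mM (held) | run made earlier |  |
| flask | 0.10 M | 1.10 equiv | 43 mM (held) |  | 2.5 h |

| run | time / h | solid electrophile / % | product / % |
|---|---|---|---|
| south-east | 0.250 | 81.7 | 3.6 |
| south-east | 0.417 | 70.5 | 10.9 |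
| south-east | 0.833 | 47.1 | 27.3 |
| south-east | 1.50 | 9.3 | 62.9 |
| south-east | 3.00 | 0 | 97.8 |
| north-west | 0.250 | 81.9 | 3.9 |
| north-west | 0.417 | 71.8 | 9.2 |
| north-west | 0.833 | 46.6 | 27.3 |
| north-west | 1.50 | 8.9 | 62.7 |
| north-west | 3.00 | 0.2 | 98.4 |

(standard deviation of a reading: 0.5 percentage points)

* part of the solid electrophile that has reacted (what has only dissolved counts as not reacted) at 2.5 h
* share of the unused nucleophile that is free and not bound as protonated nucleophile, at 2.5 h

- the earlier runs were read with a standard deviation of 0.5 percentage points
- at the start none of the solid electrophile is in solution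
- at the start none of the gas is in solution
- what has only dissolved of solid electrophile counts as not reacted
- the earlier runs do not show how much of nucleophile is bound; that part of a forecast is a guess

**The base.** The south-east and north-west runs differ in free base, 0.55 equiv against 0.83 equiv. Yet at 1.50 h they read product 62.9% and 62.7%. South-east has by then passed its base charge, and at 3.00 h it still reads 97.8% against 98.4%. So I carry the south-east rate over to your flask. The runs do not show how much nucleophile is bound, so I guess that free base stays unused. Each product then leaves one protonated nucleophile, and the gas refills the nucleophile to about 43 mM.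

**Going round.** Call the free share [nucleophile] over [nucleophile] plus [protonated nucleophile]. Under my assumption it is 43 mM over 43 mM plus [product]. Taking the whole charge as product gives a first answer of 30.1%. With the nucleophile nearly constant, the tail is roughly pseudo-first-order, though south-east still reads solid electrophile 9.3% at 1.50 h. So I interpolate the logarithm of what is not yet product between the south-east readings at 1.50 h and 3.00 h. That leaves 5.64% at 2.5 h, so 94.4% has reacted. Put back, this gives 31.3%, my value of the free share.

**The forecast.** Your hunch, the forecast, says 94.5% reacted and 70% free, and adds: “Held gas therefore keeps free nucleophile constant”. We stand close on the first number. On the second I am lower, at 31.3%.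

**The result.** The flask gives 94.8% reacted and 30.9% free, by these steps:

    acid set free + free base ⇌ salt of the base (K = 6230 M⁻¹, k = 0.0553 M⁻¹ s⁻¹)
    solid electrophile ⇌ electrophile, rate k2*(cs2 - [electrophile]) while solid is left; crystals form when [electrophile] > cs2 (solubility = 0.0860 M, k = 2.59 × 10⁻⁴ s⁻¹)
    gas ⇌ nucleophile, rate k3*(csat - [nucleophile]) (kL = 0.00632 s⁻¹)
    nucleophile + acid set free ⇌ protonated nucleophile, settled at all times (K = 65700 M⁻¹)
    acid set free → by-product carried off (k = 5.39 × 10⁻⁴ s⁻¹)
    electrophile + nucleophile → acid set free + product (k = 0.0140 M⁻¹ s⁻¹)

**Second flask.** At 2.50 h this flask holds nucleophile 0.0420 M and protonated nucleophile 0.0937 M, with 99.1% of the free base left. A neighbour flask with 0.17 M of solid electrophile reaches product 68.6% at 2.50 h. The free share reckoned from that product is 26.9%. That neighbour gives 25.1%, with nucleophile at 0.0383 M.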